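## The problem

Target 30 is a linear chain of seven benzene rings, lettered A to G from the 2,4,6-trihydroxyphenyl end to the 3,4,5-trihydroxyphenyl end, held together only by six diaryl ether oxygens and carrying eighteen free phenolic hydroxyls. Rings C and E share one pattern, written for ring E as E1 (oxygen to ring D), E2 (the only C–H), E3 to E5 (hydroxyls) and E6 (oxygen to ring F), and for ring C as C1 (oxygen to ring B), C2–H and C6 (oxygen to ring D); ring D is bonded at D1 and D4, rings B and F are 1,3,4,5-oxygenated with their ether links at positions 1 and 5, and ring A is bonded at a carbon between two hydroxyls. There is no stereocentre, so nothing has to be controlled in space; the difficulty lies in placing the oxygens and in forming four ethers (at E6, C6, D4 and the ether-bearing carbon of ring A) at carbons that lie between two oxygen-bearing neighbours. The free pyrogallol-, hydroxyquinol- and phloroglucinol-type rings are oxidised easily by air, above all in base, so every hydroxyl has to stay masked until the last step and the unmasking has to be acidic and non-oxidative. On the way, an aryl squarate (moisture), an enol ether (acid) and very electron-rich arenes (peracid) need care. The feature that opens the key step is that ring E has oxygen on five contiguous carbons. E1, E6, E5 and E4 with their oxygens map onto the four carbons of a squaric ester, the carbonyl oxygens becoming those on E1 and E4 and the ester oxygens those on E6 and E5. E3–E2 is then an alkoxyvinyl unit, so only the E1–E2 bond has to be made to close the ring.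

## Retrosynthesis

**30 from 29.** The last operation cuts eighteen O–CH3 bonds of octadecamethyl ether 29. Methyl is chosen throughout because every ring can then be bought as a methyl ether or made from one-carbon pieces. Benzyl ethers would allow hydrogenolysis but would require every building block to be remade. The forward step must cleave all alkyl–oxygen bonds and leave the six aryl–oxygen–aryl bonds intact.

**29 from 27 and 28; 27 from 24 and 2.** The bond between ring A and its ether oxygen is cut to give phenol 27 and iodide 28. Ring A comes last because a 1,3,5-trioxygenated ring is the most peracid-sensitive of the seven, and this order places it after the last peracid step. Phenol 27 is traced through formate 26 and aldehyde 25 to phenol 24 and bromoaldehyde 2 (cut of the B5–O bond). In 2 the bromine marks the ether site and the formyl group is the masked B1 oxygen, unveiled by Baeyer–Villiger oxidation. The same logic brings in rings C, D and F, so each of these rings costs one coupling and one oxidation.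

**24 from 20 and 21.** The C6–O bond is cut to give phenol 20 and bromoaldehyde 21, again via an aldehyde (22) whose formyl group becomes the C1 hydroxyl by way of formate 23. Ring C has the same pattern as ring E and could be made by repeating steps 5 to 7 on 20. The purchased ring is preferred here because it is one step shorter and keeps organolithium chemistry away from a large intermediate. The squarate sequence is held as its fallback.

**20 from 16 and 17.** The D4–O bond is cut to give phenol 16 and bromoaldehyde 17, whose para formyl group activates the bromide and later becomes the D1 hydroxyl (via aldehyde 18 and formate 19). This is the least comfortable coupling of the plan: the bromide sits between two methoxy groups and the phenol carries an ortho aryloxy group. The precursor is simpler by one ring, and 16 has a single free hydroxyl, so no site selectivity is asked.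

**16 from 13 (key disconnection).** The E1–E2 carbon–carbon bond is cut (retro-6π closure) and the four-membered ring is re-closed, leading to racemic cyclobutenone 13. The neighbouring cut is the E6–O bond itself: coupling of 5 with 21, then Baeyer–Villiger oxidation. That cut is shorter by one step on the main line and by three in total, and it is kept as the fallback. The ring expansion is preferred for ring E for three reasons. The first congested ether is made by addition–elimination at a planar squarate carbon and not by a metal coupling at a flanked bromide. Each of the five oxygens of ring E arrives from a separate small piece, which keeps ring E analogues within reach. With methyl vinyl ether 10 as the two-carbon unit the product is exactly the phenol the coupling route would give, so the two methods back each other up. The carbinol oxygen of 13 is methylated before heating: a free hydroxyl would give a hydroquinone with two hydroxyls to tell apart and a tendency to oxidise, whereas the methyl ether gives phenol 16 with only the E1 hydroxyl free. The forward step needs outward rotation of the methoxy group on the quaternary ring carbon and clean tautomerisation.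

**13 from 9 and 10.** The bond between the quaternary ring carbon and the vinyl carbon, and the O–CH3 bond of the carbinol, are cut to give mixed squarate 9 and vinyl ether 10 (lithiated to 11, adding to give alkoxide 12). The forward reaction must attack the carbonyl next to the methoxy-bearing carbon. That carbonyl is the vinylogous ester of the weaker aryloxy donor and is flanked by the smaller group.

**9 from 5 and 8; 8 from 7 from 6.** The E6–O bond is cut at the squarate stage to give phenol 5 and ester chloride 8, made from dichloride 7 and squaric acid 6. A chloride leaving group is used because exchange of a methoxy group by a phenol at a squaric diester would run against the acidity gradient, whereas a phenol displaces chloride irreversibly.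

**5 from 1 and 2.** The ether bond between ring G and position 5 of ring F is cut to give phenol 1 and bromoaldehyde 2 (via aldehyde 3 and formate 4). Both partners are purchasable, and the coupling joins an unhindered phenol to a bromide with one ortho methoxy group.

## Roads not taken

Alternative 1: aryne three-component loading of ring E.
- *Cut:* the E1–O bond to ring D and a carbon–iodine bond at E6 are cut together, leading back to an aryne of ring E released by fluoride from a silyl triflate.
- *Forward step:* the phenoxide of a ring D unit (benzyl-protected at D1) adds at E1, away from the neighbouring methoxy group, and the aryl anion at E6 takes iodine from a perfluoroalkyl iodide. The product is 5-[4-(benzyloxy)-2,6-dimethoxyphenoxy]-4-iodo-1,2,3-trimethoxybenzene A1.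
- *Merits:* a 2,6-dimethoxyphenoxide adds to an aryne without a metal and with little regard for hindrance. The D4–O–E1 ether, which the chosen plan makes by a CuI-catalysed coupling at a bromide between two methoxy groups (step 8), is formed more safely here. Regiocontrol by the methoxy group next to the aryne is reliable.
- *Weak points:* the iodide in A1 lies between an aryloxy and a methoxy group on an electron-rich ring. Turning it into the E6–O–F ether requires a CuI-catalysed Ullmann coupling at the most congested carbon of the molecule. The silyl triflate costs several steps, the aryl anion can be protonated before it meets the iodine source, and the benzyl group must be removed before ring C is attached.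
- *Comparison:* each plan forms one of the two ethers at ring E without a metal. The chosen plan spends its metal-free step on the more congested position E6, draws every ring from a purchasable compound, and accepts step 8 as the price.

Alternative 2: Dötz benzannulation for ring F.
- *Cut:* ring F is dismantled into an alkenyl(methoxy)carbene complex of Cr(CO)5 (zerovalent chromium), the ethynyl ether of ring G and one carbonyl ligand.
- *Forward step:* three carbon–carbon bonds form and give 2-(benzyloxy)-4-methoxy-6-(3,4,5-trimethoxyphenoxy)phenol A2.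
- *Merits:* the G–O–F ether is in place before the ring exists, the regiochemistry with a terminal alkyne is dependable, and the three oxygens of ring F arrive differentiated.
- *Weak points:* ring F is the ring that least needs building, since its pattern is sold as bromoaldehyde 2 and the G–O–F ether costs one step (step 1). In A2 the ring F oxygen that must bond to ring E arrives as a methyl ether indistinguishable from those of ring G, while the free hydroxyl is the central one of ring F, which the target needs only as a hydroxyl. A stoichiometric Cr(CO)5 carbene complex and a sensitive alkynyl ether have to be prepared. The pentaoxygenated rings C and E and their crowded ethers remain unsolved.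
- *Comparison:* the differentiated oxygens are a real advantage for analogues but are not needed for 30. The chosen plan places its ring construction where the substitution is densest.

Alternative 3: Danheiser benzannulation for ring D.
- *Cut:* central ring D is dismantled into a 4-aryloxy-3-ethoxycyclobutenone carrying ring E and the ethynyl ether of a ring C unit.
- *Forward step:* heating gives a vinylketene that adds the alkyne and, after ring opening and 6π closure, gives 2-[2-(allyloxy)-3,4,5-trimethoxyphenoxy]-5-[6-(benzyloxy)-2,3,4-trimethoxyphenoxy]-3-ethoxyphenol A3.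
- *Merits:* this is the most convergent of the four plans. Two halves are joined as ring D forms, both ethers at ring D arrive without any coupling at D4 (again better than step 8), and the longest linear sequence would be shorter.
- *Weak points:* in A3 the oxygens at E6 and C1 are only allyl- and benzyl-protected hydroxyls. The most crowded ether, E6–O–F, would have to be made late, by arylating a hindered phenol on a large intermediate. The ethynyl ether must be made from a phenol with two ortho oxygens, and the aryloxy-substituted cyclobutenone is an uncommon class with no simple source.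
- *Comparison:* the alternative wins on convergence. The chosen plan sets against it that the crowded E6 ether is settled first, on a small molecule, and that every later step uses a purchased ring.

Key step: step 7

Remark on the chemistry: the target has no stereocentre; cyclobutenone 13 is formed and used as the racemate, and its single stereocentre disappears in step 7.

## Route

Step 1
Reactants: 1 3,4,5-trimethoxyphenol; 2 3-bromo-4,5-dimethoxybenzaldehyde
Product: 3 3,4-dimethoxy-5-(3,4,5-trimethoxyphenoxy)benzaldehyde
Conditions: CuI (10 mol %), picolinic acid (20 mol %), K3PO4, DMSO, 90 °C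
Reagents that add atoms: none
Why: Ullmann diaryl ether coupling of an unhindered phenol with a bromide that has one ortho methoxy group; the aldehyde has no α-hydrogen and should tolerate the phosphate base.

Step 2
Reactants: 3 3,4-dimethoxy-5-(3,4,5-trimethoxyphenoxy)benzaldehyde
Product: 5 3,4-dimethoxy-5-(3,4,5-trimethoxyphenoxy)phenol, via ring F formate 4 (not isolated)
Conditions: mCPBA, CH2Cl2, 0 °C to rt; aq. NaHCO3 wash; then K2CO3 (cat.), MeOH, rt
Reagents that add atoms: mCPBA (3-chloroperoxybenzoic acid), OOC(=O)c1cccc(Cl)c1
Why: Baeyer–Villiger oxidation of an electron-rich benzaldehyde, in which the aryl group migrates to give formate 4; methanolysis then frees the phenol (overall a Dakin-type change of CHO into OH).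

Step 3
Reactants: 6 squaric acid (3,4-dihydroxycyclobut-3-ene-1,2-dione)
Product: 7 3,4-dichlorocyclobut-3-ene-1,2-dione
Conditions: (COCl)2, DMF (cat.), 1,2-dichloroethane, 50 °C
Reagents that add atoms: oxalyl chloride, O=C(Cl)C(Cl)=O
Why: Chlorination of the vinylogous acid with oxalyl chloride under DMF catalysis (Vilsmeier-type activation), the standard preparation of squaric acid dichloride.

Step 4
Reactants: 7 3,4-dichlorocyclobut-3-ene-1,2-dione
Product: 8 3-chloro-4-methoxycyclobut-3-ene-1,2-dione
Conditions: MeOH (1.0 equiv), Et2O, 0 °C to rt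
Reagents that add atoms: methanol, CO
Why: Mono-alcoholysis of a vinylogous acid chloride; the methoxy group introduced first donates into the ring and slows the second exchange, so one equivalent of methanol should stop at the ester chloride.

Step 5
Reactants: 5 3,4-dimethoxy-5-(3,4,5-trimethoxyphenoxy)phenol; 8 3-chloro-4-methoxycyclobut-3-ene-1,2-dione
Product: 9 3-methoxy-4-[3,4-dimethoxy-5-(3,4,5-trimethoxyphenoxy)phenoxy]cyclobut-3-ene-1,2-dione
Conditions: iPr2NEt, CH2Cl2, −40 to 0 °C
Reagents that add atoms: none
Why: Vinylogous acyl substitution (addition–elimination) in which the phenol displaces chloride, by far the better leaving group, so the methoxy group should stay in place; the carbon attacked is part of a flat four-membered ring, so the crowding that later surrounds E6 plays no part.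

Step 6
Reactants: 9 3-methoxy-4-[3,4-dimethoxy-5-(3,4,5-trimethoxyphenoxy)phenoxy]cyclobut-3-ene-1,2-dione; 10 methyl vinyl ether
Product: 13 racemic 3,4-dimethoxy-4-(1-methoxyvinyl)-2-[3,4-dimethoxy-5-(3,4,5-trimethoxyphenoxy)phenoxy]cyclobut-2-en-1-one, via 1-methoxyvinyllithium 11 (not isolated), via lithium alkoxide 12 (not isolated)
Conditions: 10, t-BuLi, THF, −78 to 0 °C; then 9, THF, −78 °C; then MeOTf, −78 to −20 °C; aq. NaHCO3
Reagents that add atoms: methyl trifluoromethanesulfonate (MeOTf), COS(=O)(=O)C(F)(F)F
Why: α-Lithiation of the vinyl ether gives 11, which adds 1,2 to a squarate carbonyl; the carbonyl next to the methoxy-bearing carbon is the vinylogous ester of the weaker aryloxy donor and is flanked by the smaller group, so it should be attacked preferentially, and alkoxide 12 is O-methylated in the flask. The new quaternary centre forms as a racemate and is removed in step 7.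

Step 7
Reactants: 13 racemic 3,4-dimethoxy-4-(1-methoxyvinyl)-2-[3,4-dimethoxy-5-(3,4,5-trimethoxyphenoxy)phenoxy]cyclobut-2-en-1-one
Product: 16 3,4,5-trimethoxy-2-[3,4-dimethoxy-5-(3,4,5-trimethoxyphenoxy)phenoxy]phenol, via dienylketene 14 (not isolated), via cyclohexadienone 15 (not isolated)
Conditions: degassed p-xylene, 140 °C, base-washed glassware
Reagents that add atoms: none
Why: Moore rearrangement of a 4-alkenyl-4-alkoxycyclobutenone: heating opens the bond between the carbonyl carbon and the quaternary carbon of 13 in a thermal conrotatory 4π electrocyclic ring opening. The methoxy group on the quaternary carbon, the stronger donor, should rotate outward, which turns the 1-methoxyvinyl group inward and places it cis to the ketene in (Z)-dienylketene 14. A thermal disrotatory 6π electrocyclisation then forms the one new carbon–carbon bond, between the ketene carbon (E1) and the vinyl CH2 carbon (E2), and closes six-membered ring E as cyclohexa-2,4-dienone 15, which tautomerises irreversibly to phenol 16. No stereocentre is created and the racemic centre of 13 is erased. The only selectivity required in this step is the sense of rotation at the quaternary carbon, secured by the donor preference of the alkoxy group; the placement of the aryloxy group at E6 was fixed in step 6. Because the carbinol is capped as its methyl ether, the ketene cannot be trapped by a hydroxyl to give a furanone, and the product has a single free hydroxyl at E1 and is not an oxidation-prone hydroquinone. The closest known reaction type is the thermal ring expansion of 4-alkenyl-4-hydroxy- and 4-alkoxycyclobutenones derived from squaric esters to polyoxygenated hydroquinones and their monoethers.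

Step 8
Reactants: 16 3,4,5-trimethoxy-2-[3,4-dimethoxy-5-(3,4,5-trimethoxyphenoxy)phenoxy]phenol; 17 4-bromo-3,5-dimethoxybenzaldehyde
Product: 18 3,5-dimethoxy-4-(aryloxy)benzaldehyde in which the aryloxy group is that of phenol 16 (rings D to G)
Conditions: CuI (20 mol %), picolinic acid (40 mol %), K3PO4, DMSO, 110 °C
Reagents that add atoms: none
Why: Ullmann diaryl ether coupling with a ligand suited to hindered partners; the bromide is flanked by two methoxy groups but activated by the para formyl group, and 16 offers only one hydroxyl.

Step 9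
Reactants: 18 3,5-dimethoxy-4-(aryloxy)benzaldehyde (rings D to G)
Product: 20 3,5-dimethoxy-4-(aryloxy)phenol in which the aryloxy group is that of phenol 16, via ring D formate 19 (not isolated)
Conditions: mCPBA, CH2Cl2, 0 °C to rt; aq. NaHCO3 wash; then K2CO3 (cat.), MeOH, rt
Reagents that add atoms: mCPBA (3-chloroperoxybenzoic acid), OOC(=O)c1cccc(Cl)c1
Why: Baeyer–Villiger oxidation; the migrating ring carries a para aryloxy and two meta methoxy groups and should migrate in preference to hydrogen, and the fully alkylated 1,2,3-oxygenated rings present should tolerate the peracid at this temperature.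

Step 10
Reactants: 20 3,5-dimethoxy-4-(aryloxy)phenol (rings D to G); 21 2-bromo-3,4,5-trimethoxybenzaldehyde
Product: 22 3,4,5-trimethoxy-2-(aryloxy)benzaldehyde in which the aryloxy group is that of phenol 20 (rings C to G)
Conditions: CuI (20 mol %), picolinic acid (40 mol %), K3PO4, DMSO, 100 °C
Reagents that add atoms: none
Why: Ullmann diaryl ether coupling; the bromide is activated by the ortho formyl group and the phenol has two free ortho positions, which offsets the flanking of the bromide by formyl and methoxy.

Step 11
Reactants: 22 3,4,5-trimethoxy-2-(aryloxy)benzaldehyde (rings C to G)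
Product: 24 3,4,5-trimethoxy-2-(aryloxy)phenol in which the aryloxy group is that of phenol 20, via ring C formate 23 (not isolated)
Conditions: mCPBA, CH2Cl2, 0 °C to rt; aq. NaHCO3 wash; then K2CO3 (cat.), MeOH, rt
Reagents that add atoms: mCPBA (3-chloroperoxybenzoic acid), OOC(=O)c1cccc(Cl)c1
Why: Baeyer–Villiger oxidation; the ortho aryloxy and para methoxy groups make the ring a good migrating group, and methanolysis of formate 23 frees the C1 hydroxyl.

Step 12
Reactants: 24 3,4,5-trimethoxy-2-(aryloxy)phenol (rings C to G); 2 3-bromo-4,5-dimethoxybenzaldehyde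
Product: 25 3,4-dimethoxy-5-(aryloxy)benzaldehyde in which the aryloxy group is that of phenol 24 (rings B to G)
Conditions: CuI (20 mol %), picolinic acid (40 mol %), K3PO4, DMSO, 100 °C
Reagents that add atoms: none
Why: Ullmann diaryl ether coupling of a phenol with one ortho substituent and a bromide with one ortho methoxy group, the same partner type as in step 1.

Step 13
Reactants: 25 3,4-dimethoxy-5-(aryloxy)benzaldehyde (rings B to G)
Product: 27 3,4-dimethoxy-5-(aryloxy)phenol in which the aryloxy group is that of phenol 24, via ring B formate 26 (not isolated)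
Conditions: mCPBA, CH2Cl2, 0 °C to rt; aq. NaHCO3 wash; then K2CO3 (cat.), MeOH, rt
Reagents that add atoms: mCPBA (3-chloroperoxybenzoic acid), OOC(=O)c1cccc(Cl)c1
Why: Baeyer–Villiger oxidation as in step 2; it is the last peracid step and is placed before the peracid-sensitive 1,3,5-trioxygenated ring A is introduced.

Step 14
Reactants: 27 3,4-dimethoxy-5-(aryloxy)phenol (rings B to G); 28 2-iodo-1,3,5-trimethoxybenzene
Product: 29 octadecamethyl ether of the target, 2-(aryloxy)-1,3,5-trimethoxybenzene in which the aryloxy group is that of phenol 27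
Conditions: CuI (20 mol %), picolinic acid (40 mol %), K3PO4, DMSO, 100 °C
Reagents that add atoms: none
Why: Ullmann diaryl ether coupling of an unhindered phenol with a 2,6-dimethoxyaryl iodide, a pairing with precedent in permethylated phloroglucinol ethers; iodide is chosen over bromide to help the electron-rich, doubly flanked ring react.

Step 15
Reactants: 29 octadecamethyl ether of the target
Product: 30 the target, CNP0137585.0
Conditions: BBr3 (excess), CH2Cl2, −78 °C to rt; then H2O, 0 °C; argon throughout
Reagents that add atoms: none
Why: Lewis-acid dealkylation: each aryl methyl ether binds BBr3 and loses bromomethane by bromide attack at the methyl carbon. The diaryl ether bonds offer no sp3 carbon for this attack and should survive, and the acidic, non-oxidative medium suits the air-sensitive polyphenol.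

## Compound list

1 | 3,4,5-trimethoxyphenol | COc1cc(O)cc(OC)c1OC | starting material
2 | 3-bromo-4,5-dimethoxybenzaldehyde | O=Cc1cc(Br)c(OC)c(OC)c1 | starting material
3 | 3,4-dimethoxy-5-(3,4,5-trimethoxyphenoxy)benzaldehyde | O=Cc1cc(OC)c(OC)c(Oc2cc(OC)c(OC)c(OC)c2)c1 | intermediate
4 | 3,4-dimethoxy-5-(3,4,5-trimethoxyphenoxy)phenyl formate | O=COc1cc(OC)c(OC)c(Oc2cc(OC)c(OC)c(OC)c2)c1 | intermediate (not isolated)
5 | 3,4-dimethoxy-5-(3,4,5-trimethoxyphenoxy)phenol | Oc1cc(OC)c(OC)c(Oc2cc(OC)c(OC)c(OC)c2)c1 | intermediate
6 | squaric acid (3,4-dihydroxycyclobut-3-ene-1,2-dione) | OC1=C(O)C(=O)C1=O | starting material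
7 | 3,4-dichlorocyclobut-3-ene-1,2-dione | ClC1=C(Cl)C(=O)C1=O | intermediate
8 | 3-chloro-4-methoxycyclobut-3-ene-1,2-dione | COC1=C(Cl)C(=O)C1=O | intermediate
9 | 3-methoxy-4-[3,4-dimethoxy-5-(3,4,5-trimethoxyphenoxy)phenoxy]cyclobut-3-ene-1,2-dione | COC1=C(Oc2cc(OC)c(OC)c(Oc3cc(OC)c(OC)c(OC)c3)c2)C(=O)C1=O | intermediate
10 | methyl vinyl ether (methoxyethene) | COC=C | starting material
11 | 1-methoxyvinyllithium | [Li]C(=C)OC | intermediate (not isolated)
12 | lithium alkoxide of racemic 4-hydroxy-3-methoxy-4-(1-methoxyvinyl)-2-[3,4-dimethoxy-5-(3,4,5-trimethoxyphenoxy)phenoxy]cyclobut-2-en-1-one | [Li+].[O-]C1(C(=C)OC)C(OC)=C(Oc2cc(OC)c(OC)c(Oc3cc(OC)c(OC)c(OC)c3)c2)C1=O | intermediate (not isolated)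
13 | racemic 3,4-dimethoxy-4-(1-methoxyvinyl)-2-[3,4-dimethoxy-5-(3,4,5-trimethoxyphenoxy)phenoxy]cyclobut-2-en-1-one | COC(=C)C1(OC)C(OC)=C(Oc2cc(OC)c(OC)c(Oc3cc(OC)c(OC)c(OC)c3)c2)C1=O | intermediate
14 | (3Z)-3,4,5-trimethoxy-2-[3,4-dimethoxy-5-(3,4,5-trimethoxyphenoxy)phenoxy]hexa-1,3,5-trien-1-one (dienylketene) | O=C=C(Oc1cc(OC)c(OC)c(Oc2cc(OC)c(OC)c(OC)c2)c1)/C(OC)=C(OC)\C(OC)=C | intermediate (not isolated)
15 | 3,4,5-trimethoxy-2-[3,4-dimethoxy-5-(3,4,5-trimethoxyphenoxy)phenoxy]cyclohexa-2,4-dien-1-one | O=C1CC(OC)=C(OC)C(OC)=C1Oc1cc(OC)c(OC)c(Oc2cc(OC)c(OC)c(OC)c2)c1 | intermediate (not isolated)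
16 | 3,4,5-trimethoxy-2-[3,4-dimethoxy-5-(3,4,5-trimethoxyphenoxy)phenoxy]phenol (rings E to G) | COc1cc(O)c(Oc2cc(OC)c(OC)c(Oc3cc(OC)c(OC)c(OC)c3)c2)c(OC)c1OC | intermediate
17 | 4-bromo-3,5-dimethoxybenzaldehyde | O=Cc1cc(OC)c(Br)c(OC)c1 | starting material
18 | 3,5-dimethoxy-4-{3,4,5-trimethoxy-2-[3,4-dimethoxy-5-(3,4,5-trimethoxyphenoxy)phenoxy]phenoxy}benzaldehyde (rings D to G) | O=Cc1cc(OC)c(Oc2cc(OC)c(OC)c(OC)c2Oc2cc(OC)c(OC)c(Oc3cc(OC)c(OC)c(OC)c3)c2)c(OC)c1 | intermediate
19 | formate ester of phenol 20 | O=COc1cc(OC)c(Oc2cc(OC)c(OC)c(OC)c2Oc2cc(OC)c(OC)c(Oc3cc(OC)c(OC)c(OC)c3)c2)c(OC)c1 | intermediate (not isolated)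
20 | 3,5-dimethoxy-4-{3,4,5-trimethoxy-2-[3,4-dimethoxy-5-(3,4,5-trimethoxyphenoxy)phenoxy]phenoxy}phenol | Oc1cc(OC)c(Oc2cc(OC)c(OC)c(OC)c2Oc2cc(OC)c(OC)c(Oc3cc(OC)c(OC)c(OC)c3)c2)c(OC)c1 | intermediate
21 | 2-bromo-3,4,5-trimethoxybenzaldehyde | O=Cc1cc(OC)c(OC)c(OC)c1Br | starting material
22 | 3,4,5-trimethoxy-2-(aryloxy)benzaldehyde, aryloxy being the oxy group of phenol 20 (rings C to G) | O=Cc1cc(OC)c(OC)c(OC)c1Oc1cc(OC)c(Oc2cc(OC)c(OC)c(OC)c2Oc2cc(OC)c(OC)c(Oc3cc(OC)c(OC)c(OC)c3)c2)c(OC)c1 | intermediate
23 | formate ester of phenol 24 | O=COc1cc(OC)c(OC)c(OC)c1Oc1cc(OC)c(Oc2cc(OC)c(OC)c(OC)c2Oc2cc(OC)c(OC)c(Oc3cc(OC)c(OC)c(OC)c3)c2)c(OC)c1 | intermediate (not isolated)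
24 | 3,4,5-trimethoxy-2-(aryloxy)phenol, aryloxy being the oxy group of phenol 20 | Oc1cc(OC)c(OC)c(OC)c1Oc1cc(OC)c(Oc2cc(OC)c(OC)c(OC)c2Oc2cc(OC)c(OC)c(Oc3cc(OC)c(OC)c(OC)c3)c2)c(OC)c1 | intermediate
25 | 3,4-dimethoxy-5-(aryloxy)benzaldehyde, aryloxy being the oxy group of phenol 24 (rings B to G) | O=Cc1cc(Oc2cc(OC)c(OC)c(OC)c2Oc2cc(OC)c(Oc3cc(OC)c(OC)c(OC)c3Oc3cc(OC)c(OC)c(Oc4cc(OC)c(OC)c(OC)c4)c3)c(OC)c2)c(OC)c(OC)c1 | intermediate
26 | formate ester of phenol 27 | O=COc1cc(Oc2cc(OC)c(OC)c(OC)c2Oc2cc(OC)c(Oc3cc(OC)c(OC)c(OC)c3Oc3cc(OC)c(OC)c(Oc4cc(OC)c(OC)c(OC)c4)c3)c(OC)c2)c(OC)c(OC)c1 | intermediate (not isolated)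
27 | 3,4-dimethoxy-5-(aryloxy)phenol, aryloxy being the oxy group of phenol 24 | Oc1cc(Oc2cc(OC)c(OC)c(OC)c2Oc2cc(OC)c(Oc3cc(OC)c(OC)c(OC)c3Oc3cc(OC)c(OC)c(Oc4cc(OC)c(OC)c(OC)c4)c3)c(OC)c2)c(OC)c(OC)c1 | intermediate
28 | 2-iodo-1,3,5-trimethoxybenzene | COc1cc(OC)c(I)c(OC)c1 | starting material
29 | octadecamethyl ether of the target: 2-(aryloxy)-1,3,5-trimethoxybenzene, aryloxy being the oxy group of phenol 27 | COc1cc(OC)c(Oc2cc(Oc3cc(OC)c(OC)c(OC)c3Oc3cc(OC)c(Oc4cc(OC)c(OC)c(OC)c4Oc4cc(OC)c(OC)c(Oc5cc(OC)c(OC)c(OC)c5)c4)c(OC)c3)c(OC)c(OC)c2)c(OC)c1 | intermediate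
30 | CNP0137585.0, the octadecahydroxy heptaphenyl hexaether (rings A to G) | Oc1cc(O)c(Oc2cc(O)c(O)c(Oc3cc(O)c(O)c(O)c3Oc3cc(O)c(Oc4cc(O)c(O)c(O)c4Oc4cc(O)c(O)c(Oc5cc(O)c(O)c(O)c5)c4)c(O)c3)c2)c(O)c1 | target

## Step count and risks

Total step count: 15. Longest linear sequence: 13 steps (steps 1, 2 and 5 to 15, counted from 1 and 2); steps 3 and 4 are a two-step branch that supplies 8.

**Step 7 (key step).** The most likely failure is loss of the dienylketene before it can cyclise. This would happen if the methoxy group on the quaternary carbon rotates inward, or if the enol ether is hydrolysed to a ketone before heating; the ketene then cannot reach the vinyl carbon and is consumed by oligomerisation or adventitious nucleophiles. The fallback abandons the ring construction. It sets out from 5 and returns at 16. Phenol 5 is coupled with bromoaldehyde 21 under the conditions of step 10 to give 3,4,5-trimethoxy-2-[3,4-dimethoxy-5-(3,4,5-trimethoxyphenoxy)phenoxy]benzaldehyde F1. Baeyer–Villiger oxidation as in step 2 gives the corresponding aryl formate F2, and its methanolysis gives 16.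

**Step 6.** The organolithium may attack the other carbonyl, because the aryloxy/methoxy bias is only moderate, or may displace aryloxide at the vinylogous ester carbon. The fallback removes the regiochemical question by symmetry. It sets out from 5 and 7 and returns at 13. Two equivalents of 5 with 7 and iPr2NEt give the diaryl squarate 3,4-bis[3,4-dimethoxy-5-(3,4,5-trimethoxyphenoxy)phenoxy]cyclobut-3-ene-1,2-dione F3. Reagent 11 adds to either of its equivalent carbonyls to give the lithium alkoxide of the adduct F4. Trapping with MeOTf gives racemic 4-methoxy-4-(1-methoxyvinyl)-2,3-bis[3,4-dimethoxy-5-(3,4,5-trimethoxyphenoxy)phenoxy]cyclobut-2-en-1-one F5. One equivalent of NaOMe in THF/MeOH at −40 °C then exchanges the aryloxy group on the ring carbon β to the carbonyl, the vinylogous aryl ester position, for methoxy; this gives 13 and returns one equivalent of 5.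

**Step 8.** The coupling may stall because the bromide lies between two methoxy groups and the phenol carries an ortho aryloxy group; hydrodebromination of 17 would then dominate. The fallback replaces the CuI-catalysed coupling by nucleophilic aromatic substitution. It sets out from 16 and returns at 18. The phenoxide of 16 (K2CO3, DMSO, 120 °C) displaces fluoride from 4-fluoro-3,5-dimethoxybenzaldehyde (O=Cc1cc(OC)c(F)c(OC)c1), activated by the para formyl group, and gives 18 directly without any new intermediate.

**Step 10.** Coupling at a bromide flanked by formyl and methoxy may be slow on this large phenol, with reduction of 21 competing. The fallback builds ring C by the squarate sequence used for ring E. It sets out from 20 and returns at 24. Phenol 20 and ester chloride 8 (iPr2NEt) give the mixed squarate 3-methoxy-4-aryloxycyclobut-3-ene-1,2-dione F6, in which the aryloxy group is the oxy group of 20. Addition of 11 gives the lithium alkoxide F7, and MeOTf gives the racemic 3,4-dimethoxy-4-(1-methoxyvinyl)-2-aryloxycyclobut-2-en-1-one F8. Heating as in step 7 should lead through the (Z)-dienylketene F9 and the cyclohexa-2,4-dienone F10 to 24.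

**Step 14.** The doubly flanked, electron-rich iodide may react too slowly, so that protodeiodination and decomposition of the phenoxide take over. The fallback brings ring A in as an activated benzaldehyde. It sets out from 27 and returns at 30. Phenol 27 is coupled with 17 under the conditions of step 8 to give the 3,5-dimethoxy-4-aryloxybenzaldehyde F11, in which the aryloxy group is the oxy group of 27. Baeyer–Villiger oxidation gives its formate F12, and methanolysis gives the phenol F13, which has a free hydroxyl on ring A para to the ether oxygen and seventeen methyl ethers. Treatment with BBr3 as in step 15 gives 30.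

**Step 15.** Cleavage of eighteen ethers may stop short, and the free polyphenol may oxidise during isolation, giving a mixture that cannot be purified directly. The fallback changes the isolation. It sets out from 29 and returns at 30. The crude product of the BBr3 treatment is acetylated (Ac2O, pyridine) to the octadecaacetate of the target F14, which is stable to air and can be chromatographed on silica; partially methylated material is removed at this stage. Acidic methanolysis (HCl in MeOH, argon, rt) then releases 30.

## Further compounds

F1 | step 7 | 3,4,5-trimethoxy-2-[3,4-dimethoxy-5-(3,4,5-trimethoxyphenoxy)phenoxy]benzaldehyde | O=Cc1cc(OC)c(OC)c(OC)c1Oc1cc(OC)c(OC)c(Oc2cc(OC)c(OC)c(OC)c2)c1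
F2 | step 7 | 3,4,5-trimethoxy-2-[3,4-dimethoxy-5-(3,4,5-trimethoxyphenoxy)phenoxy]phenyl formate | O=COc1cc(OC)c(OC)c(OC)c1Oc1cc(OC)c(OC)c(Oc2cc(OC)c(OC)c(OC)c2)c1
F3 | step 6 | 3,4-bis[3,4-dimethoxy-5-(3,4,5-trimethoxyphenoxy)phenoxy]cyclobut-3-ene-1,2-dione | O=C1C(=O)C(Oc2cc(OC)c(OC)c(Oc3cc(OC)c(OC)c(OC)c3)c2)=C1Oc1cc(OC)c(OC)c(Oc2cc(OC)c(OC)c(OC)c2)c1
F4 | step 6 | lithium alkoxide of racemic 4-hydroxy-4-(1-methoxyvinyl)-2,3-bis[3,4-dimethoxy-5-(3,4,5-trimethoxyphenoxy)phenoxy]cyclobut-2-en-1-one | [Li+].[O-]C1(C(=C)OC)C(Oc2cc(OC)c(OC)c(Oc3cc(OC)c(OC)c(OC)c3)c2)=C(Oc2cc(OC)c(OC)c(Oc3cc(OC)c(OC)c(OC)c3)c2)C1=O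
F5 | step 6 | racemic 4-methoxy-4-(1-methoxyvinyl)-2,3-bis[3,4-dimethoxy-5-(3,4,5-trimethoxyphenoxy)phenoxy]cyclobut-2-en-1-one | COC(=C)C1(OC)C(Oc2cc(OC)c(OC)c(Oc3cc(OC)c(OC)c(OC)c3)c2)=C(Oc2cc(OC)c(OC)c(Oc3cc(OC)c(OC)c(OC)c3)c2)C1=O
F0 | step 8 | none | none
F6 | step 10 | 3-methoxy-4-(aryloxy)cyclobut-3-ene-1,2-dione, aryloxy being the oxy group of phenol 20 | COC1=C(Oc2cc(OC)c(Oc3cc(OC)c(OC)c(OC)c3Oc3cc(OC)c(OC)c(Oc4cc(OC)c(OC)c(OC)c4)c3)c(OC)c2)C(=O)C1=O
F7 | step 10 | lithium alkoxide of racemic 4-hydroxy-3-methoxy-4-(1-methoxyvinyl)-2-(aryloxy)cyclobut-2-en-1-one, aryloxy being the oxy group of phenol 20 | [Li+].[O-]C1(C(=C)OC)C(OC)=C(Oc2cc(OC)c(Oc3cc(OC)c(OC)c(OC)c3Oc3cc(OC)c(OC)c(Oc4cc(OC)c(OC)c(OC)c4)c3)c(OC)c2)C1=O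
F8 | step 10 | racemic 3,4-dimethoxy-4-(1-methoxyvinyl)-2-(aryloxy)cyclobut-2-en-1-one, aryloxy being the oxy group of phenol 20 | COC(=C)C1(OC)C(OC)=C(Oc2cc(OC)c(Oc3cc(OC)c(OC)c(OC)c3Oc3cc(OC)c(OC)c(Oc4cc(OC)c(OC)c(OC)c4)c3)c(OC)c2)C1=O
F9 | step 10 | (3Z)-3,4,5-trimethoxy-2-(aryloxy)hexa-1,3,5-trien-1-one, aryloxy being the oxy group of phenol 20 | O=C=C(Oc1cc(OC)c(Oc2cc(OC)c(OC)c(OC)c2Oc2cc(OC)c(OC)c(Oc3cc(OC)c(OC)c(OC)c3)c2)c(OC)c1)/C(OC)=C(OC)\C(OC)=C
F10 | step 10 | 3,4,5-trimethoxy-2-(aryloxy)cyclohexa-2,4-dien-1-one, aryloxy being the oxy group of phenol 20 | O=C1CC(OC)=C(OC)C(OC)=C1Oc1cc(OC)c(Oc2cc(OC)c(OC)c(OC)c2Oc2cc(OC)c(OC)c(Oc3cc(OC)c(OC)c(OC)c3)c2)c(OC)c1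
F11 | step 14 | 3,5-dimethoxy-4-(aryloxy)benzaldehyde, aryloxy being the oxy group of phenol 27 | O=Cc1cc(OC)c(Oc2cc(Oc3cc(OC)c(OC)c(OC)c3Oc3cc(OC)c(Oc4cc(OC)c(OC)c(OC)c4Oc4cc(OC)c(OC)c(Oc5cc(OC)c(OC)c(OC)c5)c4)c(OC)c3)c(OC)c(OC)c2)c(OC)c1
F12 | step 14 | 3,5-dimethoxy-4-(aryloxy)phenyl formate, aryloxy being the oxy group of phenol 27 | O=COc1cc(OC)c(Oc2cc(Oc3cc(OC)c(OC)c(OC)c3Oc3cc(OC)c(Oc4cc(OC)c(OC)c(OC)c4Oc4cc(OC)c(OC)c(Oc5cc(OC)c(OC)c(OC)c5)c4)c(OC)c3)c(OC)c(OC)c2)c(OC)c1
F13 | step 14 | 3,5-dimethoxy-4-(aryloxy)phenol, aryloxy being the oxy group of phenol 27 | Oc1cc(OC)c(Oc2cc(Oc3cc(OC)c(OC)c(OC)c3Oc3cc(OC)c(Oc4cc(OC)c(OC)c(OC)c4Oc4cc(OC)c(OC)c(Oc5cc(OC)c(OC)c(OC)c5)c4)c(OC)c3)c(OC)c(OC)c2)c(OC)c1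
F14 | step 15 | octadecaacetate of the target | CC(=O)Oc1cc(OC(C)=O)c(Oc2cc(OC(C)=O)c(OC(C)=O)c(Oc3cc(OC(C)=O)c(OC(C)=O)c(OC(C)=O)c3Oc3cc(OC(C)=O)c(Oc4cc(OC(C)=O)c(OC(C)=O)c(OC(C)=O)c4Oc4cc(OC(C)=O)c(OC(C)=O)c(Oc5cc(OC(C)=O)c(OC(C)=O)c(OC(C)=O)c5)c4)c(OC(C)=O)c3)c2)c(OC(C)=O)c1
A1 | alternative 1 | 5-[4-(benzyloxy)-2,6-dimethoxyphenoxy]-4-iodo-1,2,3-trimethoxybenzene | COc1cc(Oc2c(OC)cc(OCc3ccccc3)cc2OC)c(I)c(OC)c1OC
A2 | alternative 2 | 2-(benzyloxy)-4-methoxy-6-(3,4,5-trimethoxyphenoxy)phenol | COc1cc(OCc2ccccc2)c(O)c(Oc2cc(OC)c(OC)c(OC)c2)c1
A3 | alternative 3 | 2-[2-(allyloxy)-3,4,5-trimethoxyphenoxy]-5-[6-(benzyloxy)-2,3,4-trimethoxyphenoxy]-3-ethoxyphenol | CCOc1cc(Oc2c(OCc3ccccc3)cc(OC)c(OC)c2OC)cc(O)c1Oc1cc(OC)c(OC)c(OC)c1OCC=C
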